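Ring A (C1 OH, C2 aryloxy, C3, C4, C6 Br, C5 H) carries at C3 a bromine ortho to the ether and meta to the hydroxyl, beyond the reach of phenol-directed bromination. C3 and its bromine are therefore delivered as dibromocarbene to a cyclopentene whose enol ether double bond joins C2 and C4 and whose C1 is a ketal. The key step forms C2–C3 and C3–C4, enlarges the five-membered ring to ring A, installs the C3 bromine and aromatises. Its precursor is the 2-bromophenyl enol ether of cyclopentane-1,2-dione mono(dimethyl ketal); the freed hydroxyl then directs bromine to C4 and C6.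

Key step: step 4

Remark on the chemistry: a cyclohexa-2,4-dienone ketal with a CH2 at C6 should not hydrolyse to the dienone, because once one alkoxy group leaves, the O-alkyl arenium ion sheds the C6 proton and C1 emerges as an alkyl ether. A dimethyl ketal is therefore used so that the cascade ends as a methyl ether (a dioxolane would end as a 2-hydroxyethyl ether), and that ether is cleaved in a separate step. Racemic compounds are drawn as one enantiomer.

Step 1
Reactants: 1 cyclopent-2-en-1-one
Product: 2 6-oxabicyclo[3.1.0]hexan-2-one (racemic cis-fused 2,3-epoxycyclopentanone)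
Conditions: 30% aq. H2O2 (1.3 equiv), NaOH (0.1 equiv), MeOH, 0 °C
Reagents that add atoms: hydrogen peroxide, OO
Why: Weitz–Scheffer nucleophilic epoxidation, in which hydroperoxide adds in conjugate fashion and the enolate closes onto the O–O bond; the cis ring fusion is the only geometry possible and the product is racemic.

Step 2
Reactants: 2 6-oxabicyclo[3.1.0]hexan-2-one, 3 2-bromophenol
Product: 5 2-(2-bromophenoxy)cyclopent-2-en-1-one, via hydroxy ketone 4 (not isolated)
Conditions: 3 (1.1 equiv), K2CO3 (0.3 equiv), DMF, 60 °C
Reagents that add atoms: none
Why: The phenoxide should open the epoxide by SN2 at C2, the carbon activated by the adjacent carbonyl, with inversion to the trans hydroxy ketone 4, and E1cB dehydration under the same base gives the 2-aryloxy enone (epoxy ketone to α-substituted enone conversion), so both stereocentres vanish.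

Step 3
Reactants: 5 2-(2-bromophenoxy)cyclopent-2-en-1-one
Product: 6 1-bromo-2-[(5,5-dimethoxycyclopent-1-en-1-yl)oxy]benzene
Conditions: MeOSiMe3 (3 equiv), Me3SiOTf (5 mol %), CH2Cl2, −78 → −30 °C; pyridine quench
Reagents that add atoms: methoxytrimethylsilane, CO[Si](C)(C)C
Why: Noyori aprotic ketalisation, in which the silyl-activated carbonyl takes up two methoxy groups with irreversible formation of hexamethyldisiloxane, and at low temperature without protic acid the aryl enol ether should neither migrate nor exchange.

Step 4
Reactants: 6 1-bromo-2-[(5,5-dimethoxycyclopent-1-en-1-yl)oxy]benzene, 7 bromoform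
Product: 10 1-bromo-2-(2-bromophenoxy)-3-methoxybenzene, via dibromocyclopropane 8 (not isolated), via diene ketal 9 (not isolated)
Conditions: CHBr3 (3 equiv), KOt-Bu (5 equiv), hexane, −20 °C → rt; filter, concentrate; then camphorsulfonic acid (10 mol %), CH2Cl2, rt
Reagents that add atoms: bromoform, BrC(Br)Br
Why: Proposed new method: singlet CBr2 from α-elimination of bromoform should add to the electron-rich enol ether, the only alkene present, to give cis-fused 8, whose strained, aryloxy-substituted bicyclo[3.1.0]hexane ionises by disrotatory two-electron electrocyclic opening with loss of the endo bromide to a cyclohexenyl cation spread over C2 and C4; bulky tert-butoxide should not attack the hindered C2, so the C5 proton is lost (directly or by E2 of the C4 bromide formed by ion-pair return) to give 9. The closest known reactions are the dihalocarbene ring expansions of cyclic enol ethers to 2-halocycloalkenones and of indenes and cyclopentadienes to haloarenes. Ring A is closed not by a cyclisation but by [2+1] cheletropic addition followed by cleavage of the shared C2–C4 bond, a five-to-six ring enlargement that creates C2–C3 and C3–C4. With acid the ketal of 9 ionises to an O-methyl arenium ion that loses the C6 proton faster than anything can trap it, so aromatisation should end at methyl ether 10 with loss of methanol. The two stereocentres of 8 are transient and the product has none. The step needs only chemoselectivity for the enol ether over ring B, while regiochemistry is fixed because the carbene carbon can only end between C2 and C4 and only C5 carries a removable proton.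

Step 5
Reactants: 10 1-bromo-2-(2-bromophenoxy)-3-methoxybenzene
Product: 12 3-bromo-2-(2-bromophenoxy)phenol, via aryloxyborane 11 (not isolated)
Conditions: BBr3 (2.5 equiv), CH2Cl2, −78 °C → rt; then H2O
Reagents that add atoms: none
Why: BBr3 O-demethylation of an aryl methyl ether, in which boron coordinates the methoxy oxygen, bromide attacks the methyl carbon by SN2 and water hydrolyses aryloxyborane 11, while the diaryl ether and the aryl bromides should be inert.

Step 6
Reactants: 12 3-bromo-2-(2-bromophenoxy)phenol
Product: 14 3,4,6-tribromo-2-(2-bromophenoxy)phenol, via dibromophenol 13 (not isolated)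
Conditions: Br2 (2.05 equiv), AcOH, rt
Reagents that add atoms: bromine, BrBr
Why: Electrophilic aromatic bromination in which the free hydroxyl directs to its para position C4 and its one open ortho position C6 (either order converges); ring B is an aryl ether of an electron-poor phenol and C5 lies between two bromines, so two equivalents should stop at the target.

Compound list
1 | cyclopent-2-en-1-one | O=C1C=CCC1 | starting material
2 | 6-oxabicyclo[3.1.0]hexan-2-one (2,3-epoxycyclopentanone; racemic, cis-fused) | O=C1CC[C@@H]2O[C@H]12 | intermediate
3 | 2-bromophenol | Oc1ccccc1Br | starting material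
4 | trans-2-(2-bromophenoxy)-3-hydroxycyclopentan-1-one (racemic; not isolated) | O=C1CC[C@H](O)[C@H]1Oc1ccccc1Br | intermediate
5 | 2-(2-bromophenoxy)cyclopent-2-en-1-one | O=C1CCC=C1Oc1ccccc1Br | intermediate
6 | 1-bromo-2-[(5,5-dimethoxycyclopent-1-en-1-yl)oxy]benzene | COC1(OC)CCC=C1Oc1ccccc1Br | intermediate
7 | bromoform | BrC(Br)Br | starting material
8 | 6,6-dibromo-1-(2-bromophenoxy)-2,2-dimethoxybicyclo[3.1.0]hexane (racemic, cis-fused; not isolated) | COC1(OC)CC[C@@H]2C(Br)(Br)[C@]12Oc1ccccc1Br | intermediate
9 | 1-bromo-2-[(2-bromo-6,6-dimethoxycyclohexa-1,3-dien-1-yl)oxy]benzene (not isolated) | COC1(OC)CC=CC(Br)=C1Oc1ccccc1Br | intermediate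
10 | 1-bromo-2-(2-bromophenoxy)-3-methoxybenzene | COc1cccc(Br)c1Oc1ccccc1Br | intermediate
11 | dibromo[3-bromo-2-(2-bromophenoxy)phenoxy]borane (not isolated) | BrB(Br)Oc1cccc(Br)c1Oc1ccccc1Br | intermediate
12 | 3-bromo-2-(2-bromophenoxy)phenol | Oc1cccc(Br)c1Oc1ccccc1Br | intermediate
13 | 3,4-dibromo-2-(2-bromophenoxy)phenol (not isolated) | Oc1ccc(Br)c(Br)c1Oc1ccccc1Br | intermediate
14 | 3,4,6-tribromo-2-(2-bromophenoxy)phenol | Oc1c(Br)cc(Br)c(Br)c1Oc1ccccc1Br | target

Total step count: 6
Longest linear sequence: 6 steps (1 to 14)

Steps most likely to fail

First risk, step 4 (the one step proposed as a new method): the aryloxy-stabilised allyl cation may be captured at C2 by tert-butoxide or adventitious water with expulsion of 2-bromophenol, a second carbene may add to the newly formed C4=C5 bond, or ring opening of the cyclopropane may stall. The fallback for step 4 uses known chemistry only, sets out from 2-bromophenol 3 and comes back to the route at phenol 12. SNAr of 3 on 3-bromo-2-fluorobenzaldehyde F1 with K2CO3 in DMF at 100 °C should give 3-bromo-2-(2-bromophenoxy)benzaldehyde F2 by displacement of the fluoride activated by the ortho formyl group. Baeyer–Villiger (Dakin-type) oxidation with mCPBA in CH2Cl2 should convert it into 3-bromo-2-(2-bromophenoxy)phenyl formate F3 through migration of the oxygen-substituted aryl group, and methanolysis with K2CO3 in MeOH should then release 12, ready for step 6.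

Second risk, step 2: base-induced isomerisation of epoxy ketone 2 to the enol of cyclopentane-1,2-dione may outrun opening by the hindered, weakly nucleophilic phenoxide, or the epoxide may open at C3. The fallback for step 2 sets out from 2-bromophenol 3 and comes back to the route at enone 5. O-Alkylation of 3 with 2-chlorocyclopentan-1-one F4 using K2CO3 in acetone should give 2-(2-bromophenoxy)cyclopentan-1-one F5 by Williamson substitution at the activated α-carbon. Thermodynamic silylation with Me3SiOTf and Et3N toward the more acidic aryloxy-bearing carbon should give {[2-(2-bromophenoxy)cyclopent-1-en-1-yl]oxy}trimethylsilane F6 as the tetrasubstituted enol ether, and Saegusa–Ito oxidation with Pd(OAc)2 (1 equiv, phosphine-free) in MeCN at rt should then deliver 5 by β-hydride elimination toward C3.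

Third risk, step 3: reversion of the acyclic ketal to the enone, or loss of methanol to a methoxy diene, during isolation. The fallback for step 3 changes the protecting-group plan, sets out from enone 5 and comes back to the route at phenol 12. Treatment of 5 with 1,2-bis(trimethylsilyloxy)ethane and catalytic Me3SiOTf in CH2Cl2 at −78 °C should give the sturdier cyclic ketal 6-(2-bromophenoxy)-1,4-dioxaspiro[4.4]non-6-ene F7 in place of 6. Under the conditions of step 4 this should pass through 6,6-dibromo-1-(2-bromophenoxy)spiro[bicyclo[3.1.0]hexane-2,2'-[1,3]dioxolane] F8 and then 7-bromo-6-(2-bromophenoxy)-1,4-dioxaspiro[4.5]deca-6,8-diene F9 before acid opens the dioxolane with aromatisation to 2-[3-bromo-2-(2-bromophenoxy)phenoxy]ethan-1-ol F10 as a hydroxyethyl ether. Excess BBr3 in CH2Cl2 should then cleave that ether to 12.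

Further compounds
F1 | step 4 | 3-bromo-2-fluorobenzaldehyde (purchased) | O=Cc1cccc(Br)c1F
F2 | step 4 | 3-bromo-2-(2-bromophenoxy)benzaldehyde | O=Cc1cccc(Br)c1Oc1ccccc1Br
F3 | step 4 | 3-bromo-2-(2-bromophenoxy)phenyl formate | O=COc1cccc(Br)c1Oc1ccccc1Br
F4 | step 2 | 2-chlorocyclopentan-1-one (purchased, racemic) | O=C1CCCC1Cl
F5 | step 2 | 2-(2-bromophenoxy)cyclopentan-1-one (racemic) | O=C1CCCC1Oc1ccccc1Br
F6 | step 2 | {[2-(2-bromophenoxy)cyclopent-1-en-1-yl]oxy}trimethylsilane | C[Si](C)(C)OC1=C(Oc2ccccc2Br)CCC1
F7 | step 3 | 6-(2-bromophenoxy)-1,4-dioxaspiro[4.4]non-6-ene | Brc1ccccc1OC1=CCCC12OCCO2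
F8 | step 3 | 6,6-dibromo-1-(2-bromophenoxy)spiro[bicyclo[3.1.0]hexane-2,2'-[1,3]dioxolane] (racemic, cis-fused) | O1CCOC12CC[C@@H]3C(Br)(Br)[C@]23Oc2ccccc2Br
F9 | step 3 | 7-bromo-6-(2-bromophenoxy)-1,4-dioxaspiro[4.5]deca-6,8-diene | Brc1ccccc1OC1=C(Br)C=CCC12OCCO2
F10 | step 3 | 2-[3-bromo-2-(2-bromophenoxy)phenoxy]ethan-1-ol | OCCOc1cccc(Br)c1Oc1ccccc1Br
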